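**Retrosynthetic overview**
1. Ilimaquinone is cut at C11–quinone. A C11 primary radical from the C12 carboxylic acid (Barton decarboxylation, Giese-type addition) is added to commercial 2,5-dimethoxy-1,4-benzoquinone. The OH/OMe pattern is set by a last-step chelation-directed mono-O-demethylation.
2. The exocyclic 4(18)-ene acid comes from its endocyclic Δ3 isomer by contra-thermodynamic alkene transposition (decatungstate/cobaloxime).
3. The Δ3 acid comes from (+)-sclareolide in one biomimetic cascade. The tertiary C8 cation is followed by four suprafacial 1,2-shifts (H-9→C8, Me-10→C9, H-5→C10, Me-4→C5) and loss of a C4 proton.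
4. No ring is built. The decalin comes from the chiral pool and the quinone is a commercial building block. C5, C8, C9 and C10 are all set in the cascade, with chirality transferred from sclareolide.

**Assumption:** (+)-sclareolide, 2,5-dimethoxy-1,4-benzoquinone and 1-hydroxypyridine-2-thione are commercial. Under prolonged BF3 exposure the cascade funnels mainly to the Δ3 acid 2 (the more substituted alkene).

---

**Step 1**
Reactants: 1 (+)-sclareolide
Product: 2 Δ3-ene rearranged acid (avarane skeleton)
Conditions: BF3·OEt2 (3 equiv), CH2Cl2, 0 °C → rt, 6 h; sat. NaHCO3 quench; extract the acid into aq. Na2CO3, acidify with 1 M citric acid at 0 °C, extract with Et2O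
Reagents that add atoms: none
Why: Proposed new method: BF3 binds the lactone C=O, so the tertiary C8–O bond ionises as in an AAL1 tert-alkyl ester cleavage, giving the C8 cation and a BF3-bound carboxylic acid. In the trans-decalin chair this cation runs the clerodane/avarane-type cascade of suprafacial trans-diaxial shifts. H-9α moves to C8α. Me-10β moves to C9β, which pushes the CH2CO2H chain to the α (equatorial) position. H-5α moves to C10α. Me-4β moves to C5β. The C4 cation then loses a proton to give the Δ3 alkene. The closest known reaction is the BF3-induced drimane → 4,9-friedodrimane rearrangement used in avarol and aureol syntheses. Any exomethylene isomer formed is carried through Step 2 unchanged. The net change is an isomerisation (C16H26O2 → C16H26O2).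

**Step 2**
Reactants: 2 Δ3-ene acid
Product: 3 Δ4(18)-exomethylene acid
Conditions: (nBu4N)4W10O32 (TBADT, 2 mol %), Co(dmgH)2(py)Cl (5 mol %), MeCN, 390 nm LEDs, 25 °C, 24 h; AgNO3–SiO2 chromatography, with unreacted 2 recycled
Reagents that add atoms: none
Why: Proposed new method: excited decatungstate abstracts an allylic H from the C18 methyl of 2 to give the C3–C4–C18 allyl radical. Co(II) captures the less hindered primary terminus (C18) as an allyl-Co(III). Protodemetalation (SE2′, with the substrate CO2H or the cobalt-bound proton as the proton source) delivers H to C3 and forms the less stable C4=C18 alkene. The closest known reaction is photochemical contra-thermodynamic positional alkene isomerisation (decatungstate/cobaloxime) of 1-methylcycloalkenes to methylenecycloalkanes. No stereocentre is touched, and C8–H and C10–H (tertiary) are the competing but less activated HAT sites.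

**Step 3**
Reactants: 3 exomethylene acid; 4 1-hydroxypyridine-2(1H)-thione
Product: 5 Barton PTOC ester of 3
Conditions: DCC (1.2 equiv), DMAP (0.1 equiv), CH2Cl2, 0 °C → rt, 3 h, in the dark
Reagents that add atoms: 4, 1-hydroxypyridine-2(1H)-thione, ON1C=CC=CC1=S (supplies the O-acyl thiohydroxamate unit). DCC, C1CCC(CC1)N=C=NC1CCCCC1, leaves no atoms in the product (it becomes dicyclohexylurea).
Why: Carbodiimide-mediated esterification (Steglich-type) gives the thiohydroxamate ester. No acid chloride is used, so no HCl is generated to add to the exocyclic alkene. All stereocentres are remote and unchanged.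

**Step 4**
Reactants: 5 PTOC ester; 6 2,5-dimethoxy-1,4-benzoquinone
Product: 7 2-alkyl-3,6-dimethoxy-1,4-benzoquinone (alkyl = the decalinylmethyl group of 3)
Conditions: 6 (3 equiv), CH2Cl2, 10 °C, visible light (300 W tungsten lamp), 1 h; then MnO2, rt, 30 min
Reagents that add atoms: none
Why: Barton decarboxylative radical generation followed by Giese-type addition. Light cleaves the N–O bond and CO2 is lost. The nucleophilic primary neopentyl C11 radical adds to an unsubstituted CH position of the electron-poor quinone. Excess 6 and MnO2 reoxidise the semiquinone or hydroquinone adducts to 7. The radical is not stereogenic, and C9 is untouched. The C11 radical (equatorial on C9) and C4=C18 (equatorial on C5) are 1,3-diequatorial across ring B, so 5-exo cyclisation is geometrically blocked.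

**Step 5**
Reactants: 7
Product: 8 (+)-ilimaquinone
Conditions: BCl3 (1.2 equiv, 1 M in CH2Cl2), 2,6-di-tert-butyl-4-methylpyridine (1.5 equiv), CH2Cl2, −78 → 0 °C, 1 h; quench with water/dilute HCl
Reagents that add atoms: none (the OH oxygen is the original OMe oxygen; the methyl leaves as MeCl)
Why: Proposed new method: BCl3 forms a five-membered chelate between the unhindered carbonyl (the one flanked by the ring CH) and its adjacent OMe, which is the OMe next to the alkyl-bearing carbon, and chloride removes that methyl. The other carbonyl is flanked by the bulky C9-derived neopentyl substituent and is much less accessible, so the distal OMe survives. The closest known reaction is BCl3 ortho-demethylation of α-methoxy carbonyl compounds. The hindered base scavenges HCl to protect the exocyclic alkene.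

---

**Compound list**

1 | (+)-sclareolide, (3aR,5aS,9aS,9bR)-3a,6,6,9a-tetramethyldecahydronaphtho[2,1-b]furan-2-one | C[C@]12CCCC(C)(C)[C@@H]1CC[C@]3(C)[C@@H]2CC(=O)O3 | starting material
2 | Δ3-ene rearranged acid (avarane numbering: 3-ene, 5β-Me, 10α-H, 9β-Me/9α-CH2CO2H, 8β-Me/8α-H; trans-decalin) | CC1=CCC[C@H]2[C@](C)(CC(=O)O)[C@@H](C)CC[C@]12C | intermediate
3 | Δ4(18)-exomethylene acid, 2-(1,2,4a-trimethyl-5-methylidene-decahydronaphthalen-1-yl)acetic acid, same relative and absolute configuration as 2 | C=C1CCC[C@H]2[C@](C)(CC(=O)O)[C@@H](C)CC[C@]12C | intermediate
4 | 1-hydroxypyridine-2(1H)-thione | ON1C=CC=CC1=S | starting material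
5 | Barton PTOC ester of 3 (O-acyl 1-hydroxypyridine-2-thione) | C=C1CCC[C@H]2[C@](C)(CC(=O)ON3C=CC=CC3=S)[C@@H](C)CC[C@]12C | intermediate
6 | 2,5-dimethoxy-1,4-benzoquinone | COC1=CC(=O)C(OC)=CC1=O | starting material
7 | 2-alkyl-3,6-dimethoxy-1,4-benzoquinone (alkyl = decalinylmethyl of 3) | C=C1CCC[C@H]2[C@](C)(CC3=C(OC)C(=O)C=C(OC)C3=O)[C@@H](C)CC[C@]12C | intermediate
8 | (+)-ilimaquinone | C=C1CCC[C@H]2[C@](C)(CC3=C(O)C(=O)C=C(OC)C3=O)[C@@H](C)CC[C@]12C | target

**Total step count:** 5. **Longest linear sequence:** 5 steps (1 → 2 → 3 → 5 → 7 → 8).

**Three steps most likely to fail**
1. **Step 1 (cascade).** BF3 may not ionise the lactone cleanly. The carboxyl group can re-trap the cations as a lactone, the C8 cation can simply lose a proton to give 8(17)-ene or Δ7 acids, and the cascade can stop part-way. *Fallback (different approach):* reverse the order so the rearrangement runs on an arene-bearing drimane. Open sclareolide to the 8(17)-ene homodrimenoic acid, then couple its PTOC ester to 6 by the Step 3–4 sequence. Reduce with Na2S2O4 and bis-methylate to the tetramethoxyarene. Run the BF3 backbone rearrangement with no carboxyl present. Then oxidise with CAN, accepting a separable quinone regioisomer mixture, and finish as in Step 5.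
2. **Step 2 (contra-thermodynamic isomerisation).** Decatungstate may abstract the tertiary C8–H or C10–H instead, or abstract C2–H to give a Δ2 alkene, or the reaction may stall at a photostationary mixture. *Fallback:* Mukaiyama hydration (Co(acac)2, PhSiH3, O2) converts 2 into the C4 tertiary alcohol. Dehydrate with Martin sulfurane, separate the exo and endo alkenes on AgNO3–SiO2, and recycle the endo alkene through hydration.
3. **Step 5 (regioselective demethylation).** BCl3 could cleave the distal OMe and give the regioisomeric hydroxyquinone, or it could add HCl to or isomerise the exocyclic alkene. *Fallback:* move the differentiation before the coupling. Mono-hydrolyse 6 to 2-hydroxy-5-methoxy-1,4-benzoquinone (unambiguous, because the two OMe groups of 6 are equivalent), run the Step 4 radical addition on it, and separate the regioisomers by chromatography.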